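## Structural features

The target is an achiral diarylmethane: two benzene rings joined through one CH2 group, with no stereocentre, so nothing has to be controlled in three dimensions. Ring A is pentasubstituted. A methoxy carbon sits between two hydroxyl carbons (a 2-methoxyresorcinol); next to one hydroxyl comes the benzyl-bearing carbon, then the CH2OH-bearing carbon, and a single ring CH closes the circle. Ring B is a 2,3-dibromo-4,5-dihydroxyphenyl group, a catechol with two adjacent bromines, one of them ortho to the bridging CH2. The fragile points are:
- the free catechol, which air oxidises to the ortho-quinone in base;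
- the two aryl C–Br bonds, which are lost to alkyllithiums, zerovalent palladium or dissolving metals;
- the ring A benzylic alcohol, which sits para to the methoxy group and can ionise in acid;
- the single ring A CH, a resorcinol-type position open to electrophiles such as formaldehyde.

The real difficulty is the contiguous substitution of ring A, above all placing the benzyl group between a hydroxyl carbon and the CH2OH carbon without ambiguity. The key step uses the 1,3-relationship of the two ring A hydroxyl carbons with the methoxy carbon between them. These three carbons are C4, C5 and C6 of a linear 2,4,6-trioxo ester, the ring CH is C3, the CH2OH-bearing carbon is the keto carbon C2 (its ester carbon C1 becomes CH2OH), and the benzyl-bearing carbon is C7. One C2–C7 aldol bond therefore closes ring A with every substituent already in place.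

## Logic of the disconnections

**20 back to 19.** No skeletal bond is cut. The CH2OH carbon of ring A is returned to the ester oxidation level. The ester is what the ring-forming step leaves on this carbon, and putting the reduction last means that no benzylic alcohol exists when acid is used. The forward step must reduce an ester beside four acidic OH groups and two aryl C–Br bonds, so it needs an excess of an aluminium hydride that leaves aryl bromides alone.

**19 back to 18.** The two catechol O–H bonds of ring B are exchanged for O–CH2OCH3 acetal bonds. A free catechol cannot pass through amide bases and a base-mediated cyclisation, whereas these acetals survive both and leave under acid. Doing this cleavage on the ester, in methanol, removes two risks at once: the released C1 unit is trapped as dimethoxymethane, and there is no benzylic alcohol to solvolyse. The forward step needs only acid that spares the methyl ester and the aryl methyl ether.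

**18 back to 16.** The ring A bond between the benzyl-bearing carbon and the ester-bearing carbon is cut and water is added back, which unfolds the arene into the open chain 16. A pentasubstituted ring with five different neighbours becomes a linear chain whose carbon order already encodes the substitution pattern. The forward step must close through carbon and not oxygen, and by one aldol mode only, which is why base and not acid is used. The methoxy-bearing carbon of 16 is racemic and enolisable and disappears on aromatisation, so 16 is written without a configuration there.

**16 back to 12 and 13.** The bond between the keto-ester carbonyl C2 and the CH2 carbon C3 is cut, a Claisen-type acylation. This removes the most reactive terminus and leaves a simple 1,3-diketone plus a symmetrical diester. The forward step needs second deprotonation of 12 at its methyl group and not at its CH2, a single addition to 13, and a base that does not exchange with aryl bromides.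

**12 back to 10 and 7.** The bond between the benzylic carbon and the CH2 alpha to the ketone is cut. This is the convergent union of the ring B fragment with the five-carbon chain. The forward step needs alkylation at the terminal carbon of dianion 11 and not at its central carbon, which the dianion's reactivity order provides.

**10 back to 9 and 8.** The C–OCH3 bond at the central carbon is cut. That carbon is the nucleophilic site of a 1,3-diketone, so oxygen is brought in by reversing its polarity through a diazo compound and a metal carbenoid. The forward steps are diazo transfer to 8 and O–H insertion into methanol, which must outrun Wolff rearrangement of 9.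

**7 back to 6 and 5.** The benzylic C–Br bond is traced to C–OH and then to the aldehyde C=O. These are functional-group changes only. The bromide is made under neutral conditions because the acetal ethers are acid-labile.

**5 back to 4, 3 and 1.** The two acetal O–C bonds are removed, the catechol is traced to a guaiacol (one O–CH3 bond), and the two aryl C–Br bonds are cut one after the other through 2. In 1 the hydroxyl and methoxy groups leave only one site for each bromine, so the ring B pattern is fixed at the outset.

## Other disconnections considered

**Alternative 1:** The cut is at the two ring B C–Br bonds, made at the very end. The bromine-free diarylmethane A1 (ring B a free catechol, ring A deactivated as diacetate and ester) would be treated with two equivalents of electrophilic bromine to give A2. The bromine source would be Br2 in acetic acid, or bromide with H2O2 and catalytic NH4VO3.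
- In favour: it mirrors the likely biogenesis. No C–Br bond has to pass through polyanion or hydride steps, so alkyllithium bases, hydrogenation and palladium chemistry would all be open for building A1; on this point it is better than the chosen plan. An aluminium hydride would reduce the ester of A2 and strip both acetates in one operation, so its endgame is the equal of the chosen one.
- Against: ring B of A1 has three open positions. The first bromine should enter para to one hydroxyl, beside the bridging CH2. The second must then choose between the carbon ortho to the other hydroxyl (wanted) and the carbon between hydroxyl and bridge. Tribromination, oxidation of the catechol to the ortho-quinone, and attack at the one ring A CH are further leaks.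
- Comparison: in the chosen plan both bromines are placed on 1, where the directing groups leave a single site for each. Alternative 1 moves a delicate selectivity between similar positions to the last stage, where material is most valuable. A1 still has to be assembled with the full ring A pattern, so the step count is about equal and the main structural problem stays unsolved.

**Alternative 2:** The cut is at two ring A bonds: between the ring CH and the CH2O-bearing carbon, and between a hydroxyl carbon and the carbon that carries ring B. In this plan the bridge is a ketone, not CH2. Diene A3 would add to ynone A4 in a Diels–Alder reaction and the adduct would aromatise by loss of methanol to give benzophenone A5.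
- In favour: the regiochemistry follows from polarity matching, the nucleophilic CH2 terminus of A3 bonding to the beta carbon of A4. Thermal, neutral conditions should tolerate aryl bromides and acetal ethers. The CH2OH carbon arrives at the right oxidation level, so no ester reduction on a polyphenol is needed; on this point it is better than the chosen plan. It is the equal of the chosen plan in building ring A with all three oxygens in place.
- Against: A5 has C=O where the target has CH2. Deoxygenating a hindered, hydrogen-bonded ortho-hydroxy benzophenone is awkward here: ionic hydrogenation is acidic and threatens the acetal and silyl ethers, while dissolving metals or catalytic hydrogenation threaten C–Br. A3 is a hydrolytically sensitive, tetra-oxygenated diene. Its adduct could aromatise by losing either methanol or silanol, and only the first gives the free hydroxyl.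
- Comparison: both plans make ring A from acyclic carbon. The chosen aldol delivers the bridge directly as CH2 and needs no sensitive diene. Alternative 2 adds one or two steps for the ketone removal and the extra protecting group, so it is somewhat longer.

**Alternative 3:** The cut is at both bonds of the bridging CH2. Phenol A6, formaldehyde A7 and boronic acid A8 would condense to the benzodioxaborin A9. Acid activation would ionise its benzylic C–O bond, giving ortho-quinone methide character at the exocyclic carbon, and the ring B aryl group would migrate from boron to that carbon to give A10.
- In favour: ring A comes from a commercial gallate-type ester. Only one position ortho to the free hydroxyl of A6 is open, so the site of attack is unambiguous. Both bridge bonds form in one operation without polyanion chemistry. On paper this is the shortest sequence, the equal or the better of the chosen plan in step count.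
- Against: the reacting position is squeezed between a hydroxyl and an ester on an electron-poor ring, so formation of A9 should be slow. The migrating aryl group carries an ortho bromine, and the acid needed for activation threatens the acetal ethers. A8 is hard to reach: an acetal-directed metalation would choose the wrong ring hydrogen, and halogen–metal exchange would have to distinguish three halogens. A6 requires desymmetrising a symmetric diol.
- Comparison: Alternative 3 uses an intact ring A and is more convergent. The chosen plan is longer but rests on carbonyl chemistry in which each bond has one sensible place to form. The mechanistic risk of Alternative 3 is concentrated in its single key operation and in the supply of A8.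

Key step: step 10

Remark: 16 is a mixture of enol tautomers and is racemic and labile at its methoxy-bearing carbon, so 16 and 17 are written as keto forms without configuration.

## Route

Step 1
Reactants: 1 vanillin (4-hydroxy-3-methoxybenzaldehyde)
Product: 3 2,3-dibromo-4-hydroxy-5-methoxybenzaldehyde, via 5-bromovanillin 2 (not isolated)
Conditions: Br2 (1.05 equiv), AcOH, rt; then Fe powder (5 mol %), Br2 (1.3 equiv), AcOH, 50 °C
Reagents that add atoms: bromine, BrBr
Why: Two electrophilic aromatic brominations; the phenol sends the first bromine ortho to itself (2), and with the phenol's ortho and para sites then filled the methoxy group directs the second, FeBr3-assisted bromination to its para position, the carbon between the first bromine and the formyl group.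

Step 2
Reactants: 3 2,3-dibromo-4-hydroxy-5-methoxybenzaldehyde
Product: 4 2,3-dibromo-4,5-dihydroxybenzaldehyde
Conditions: AlCl3 (1.5 equiv), pyridine (4.5 equiv), CH2Cl2, reflux; then 2 M HCl
Reagents that add atoms: none
Why: Chelation-assisted demethylation of an ortho-hydroxy anisole; aluminium bridges the phenoxide and the methoxy oxygen and pyridine removes the methyl group by SN2, while the aldehyde and aryl bromides are inert.

Step 3
Reactants: 4 2,3-dibromo-4,5-dihydroxybenzaldehyde
Product: 5 2,3-dibromo-4,5-bis(methoxymethoxy)benzaldehyde
Conditions: MOMCl (3 equiv), iPr2NEt (4 equiv), CH2Cl2, 0 °C → rt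
Reagents that add atoms: chloromethyl methyl ether, COCCl
Why: Standard O-alkylation of phenols to methoxymethyl acetals; these ethers withstand amide bases, hydride and carbonate and are removed later by acid.

Step 4
Reactants: 5 2,3-dibromo-4,5-bis(methoxymethoxy)benzaldehyde
Product: 6 [2,3-dibromo-4,5-bis(methoxymethoxy)phenyl]methanol
Conditions: NaBH4 (1 equiv), MeOH–THF, 0 °C
Reagents that add atoms: none
Why: Borohydride reduction of an aryl aldehyde; aryl bromides and acetal ethers are untouched.

Step 5
Reactants: 6 [2,3-dibromo-4,5-bis(methoxymethoxy)phenyl]methanol
Product: 7 2,3-dibromo-1-(bromomethyl)-4,5-bis(methoxymethoxy)benzene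
Conditions: CBr4 (1.3 equiv), PPh3 (1.3 equiv), CH2Cl2, 0 °C
Reagents that add atoms: carbon tetrabromide, BrC(Br)(Br)Br
Why: Appel reaction of a primary benzylic alcohol; the neutral conditions avoid the HBr that would cleave the acetal ethers, and the electron-rich bromide is used without delay.

Step 6
Reactants: 8 acetylacetone (pentane-2,4-dione)
Product: 9 3-diazopentane-2,4-dione
Conditions: 4-AcNHC6H4SO2N3 (1.05 equiv), Et3N (1.2 equiv), MeCN, 0 °C → rt
Reagents that add atoms: 4-acetamidobenzenesulfonyl azide, CC(=O)Nc1ccc(cc1)S(=O)(=O)N=[N+]=[N-]
Why: Regitz diazo transfer to an active methylene; this sulfonyl azide is chosen as the safer-handling transfer reagent and its sulfonamide by-product is removed by filtration.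

Step 7
Reactants: 9 3-diazopentane-2,4-dione
Product: 10 3-methoxypentane-2,4-dione
Conditions: Rh2(OAc)4 (1 mol %), MeOH (10 equiv), PhMe, 80 °C
Reagents that add atoms: methanol, CO
Why: Rhodium-carbenoid O–H insertion into methanol; the catalysed path runs well below the temperature of thermal Wolff rearrangement, and excess alcohol captures the carbenoid.

Step 8
Reactants: 10 3-methoxypentane-2,4-dione; 7 2,3-dibromo-1-(bromomethyl)-4,5-bis(methoxymethoxy)benzene
Product: 12 1-[2,3-dibromo-4,5-bis(methoxymethoxy)phenyl]-4-methoxyhexane-3,5-dione, via dilithium 3-methoxypenta-1,3-diene-2,4-diolate 11 (not isolated)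
Conditions: 10 (1.3 equiv), LiN(iPr)2 (2.05 equiv per 10), THF, −78 → 0 °C; then 7 (1.0 equiv), −78 → 0 °C; aq. NH4Cl
Reagents that add atoms: none
Why: Terminal alkylation of a 1,3-diketone dianion; the last-formed, least stabilised carbanion of 11 is the one that attacks the benzylic bromide by SN2. An amide base is used because an alkyllithium would exchange with the aryl bromides, and ring B has no hydrogen ortho to bromine from which an aryne could form.

Step 9
Reactants: 12 1-[2,3-dibromo-4,5-bis(methoxymethoxy)phenyl]-4-methoxyhexane-3,5-dione; 13 dimethyl oxalate
Product: 16 methyl 8-[2,3-dibromo-4,5-bis(methoxymethoxy)phenyl]-5-methoxy-2,4,6-trioxooctanoate, via dilithium dienolate 14 (not isolated), via lithium hemiketal adduct 15 (not isolated)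
Conditions: LiN(iPr)2 (2.2 equiv), THF, −78 → −30 °C; cannulate into 13 (3 equiv), THF, −78 °C; AcOH (5 equiv), −78 → 0 °C; crude 16 used directly
Reagents that add atoms: none
Why: Claisen-type acylation of a 1,3-diketone dianion; kinetic second deprotonation should favour the methyl group over the CH2, and the methyl carbanion of 14 adds once to the oxalate. At −78 °C the chelated adduct 15 should persist until the acid quench, which prevents proton transfer from the acidic product to unreacted 14 and prevents a second addition; inverse addition into excess 13 serves the same end.

Step 10
Reactants: 16 methyl 8-[2,3-dibromo-4,5-bis(methoxymethoxy)phenyl]-5-methoxy-2,4,6-trioxooctanoate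
Product: 18 methyl 2-[2,3-dibromo-4,5-bis(methoxymethoxy)benzyl]-3,5-dihydroxy-4-methoxybenzoate, via cyclic aldol 17 (not isolated)
Conditions: K2CO3 (3 equiv), MeOH, Ar, 0 → 45 °C; then AcOH
Reagents that add atoms: none
Why: Carbonate in methanol converts 16 into its enolates, and the enolate carbon C7 (the CH2 beside the terminal C6 ketone, carrying the arylmethyl tail) adds to the C2 carbonyl of the alpha-keto ester, the most electrophilic carbonyl of the chain, to give aldol 17. The closest known reaction type is the biomimetic polyketide aldol cyclisation of a 2,4,6-tricarbonyl chain to a resorcinol (heptane-2,4,6-trione to orcinol); here the chain ends in a keto ester, so a resorcylate results. The closure is a 6-(enolendo)-exo-trig aldol forming the C2–C7 bond, which is the ring A bond between the ester-bearing and the benzyl-bearing carbon. E1cB loss of water from 17 across C2–C3 and enolisation of the C4 and C6 ketones give the arene, and aromatisation makes the sequence irreversible. No stereocentre survives, since C5 of 16 and the three sp3 centres of 17 all become sp2. The step needs closure through carbon and one aldol mode: under base any closure through oxygen stays reversible whereas acid would end at a 4-pyranone, and C7 to C2 is the only six-membered C–C closure the chain allows. The one conceivable competitor, five-membered Dieckmann attack of the hindered diketonate carbon C5 on the ester, pairs a poorer nucleophile with a poorer electrophile. Methanol as solvent makes ester exchange invisible, and the mild base leaves acetal ethers and aryl bromides alone.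

Step 11
Reactants: 18 methyl 2-[2,3-dibromo-4,5-bis(methoxymethoxy)benzyl]-3,5-dihydroxy-4-methoxybenzoate
Product: 19 methyl 2-(2,3-dibromo-4,5-dihydroxybenzyl)-3,5-dihydroxy-4-methoxybenzoate
Conditions: HCl (1.5 M, from AcCl) in MeOH, 40 °C
Reagents that add atoms: none
Why: Acid-catalysed methanolysis of the two aryl methoxymethyl acetals; methanol traps the released C1 unit as dimethoxymethane so it cannot attack the free ring A position, the methyl ester only exchanges with itself, and no benzylic alcohol is yet present to ionise.

Step 12
Reactants: 19 methyl 2-(2,3-dibromo-4,5-dihydroxybenzyl)-3,5-dihydroxy-4-methoxybenzoate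
Product: 20 3,4-dibromo-5-{[2,4-dihydroxy-6-(hydroxymethyl)-3-methoxyphenyl]methyl}benzene-1,2-diol (target)
Conditions: iBu2AlH (8 equiv, PhMe solution), THF, 0 °C → rt; aq. potassium sodium tartrate (KNaC4H4O6), then dilute HCl to pH 3, Ar
Reagents that add atoms: none
Why: Aluminium hydride reduction of an aryl ester to the benzylic alcohol; the four phenols are first converted to aluminium phenoxides, which is why a large excess is used. Excess iBu2AlH is the usual reagent for esters that carry free phenols, and it does not attack aryl bromides at these temperatures.

## Compound list

1 | vanillin (4-hydroxy-3-methoxybenzaldehyde) | COc1cc(C=O)ccc1O | starting material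
2 | 5-bromovanillin (3-bromo-4-hydroxy-5-methoxybenzaldehyde; formed in the flask, not isolated) | COc1cc(C=O)cc(Br)c1O | intermediate
3 | 2,3-dibromo-4-hydroxy-5-methoxybenzaldehyde | COc1cc(C=O)c(Br)c(Br)c1O | intermediate
4 | 2,3-dibromo-4,5-dihydroxybenzaldehyde | O=Cc1cc(O)c(O)c(Br)c1Br | intermediate
5 | 2,3-dibromo-4,5-bis(methoxymethoxy)benzaldehyde | COCOc1cc(C=O)c(Br)c(Br)c1OCOC | intermediate
6 | [2,3-dibromo-4,5-bis(methoxymethoxy)phenyl]methanol | COCOc1cc(CO)c(Br)c(Br)c1OCOC | intermediate
7 | 2,3-dibromo-1-(bromomethyl)-4,5-bis(methoxymethoxy)benzene | COCOc1cc(CBr)c(Br)c(Br)c1OCOC | intermediate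
8 | acetylacetone (pentane-2,4-dione) | CC(=O)CC(C)=O | starting material
9 | 3-diazopentane-2,4-dione | CC(=O)C(=[N+]=[N-])C(C)=O | intermediate
10 | 3-methoxypentane-2,4-dione | CC(=O)C(OC)C(C)=O | intermediate
11 | dilithium 3-methoxypenta-1,3-diene-2,4-diolate (dianion of 10; not isolated) | C=C(O[Li])C(OC)=C(C)O[Li] | intermediate
12 | 1-[2,3-dibromo-4,5-bis(methoxymethoxy)phenyl]-4-methoxyhexane-3,5-dione (racemic, enolisable) | CC(=O)C(OC)C(=O)CCc1cc(OCOC)c(OCOC)c(Br)c1Br | intermediate
13 | dimethyl oxalate | COC(=O)C(=O)OC | starting material
14 | dilithium 6-[2,3-dibromo-4,5-bis(methoxymethoxy)phenyl]-3-methoxyhexa-1,3-diene-2,4-diolate (dianion of 12; not isolated) | C=C(O[Li])C(OC)=C(O[Li])CCc1cc(OCOC)c(OCOC)c(Br)c1Br | intermediate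
15 | lithium hemiketal adduct of 14 and 13: dilithium salt of methyl 8-[2,3-dibromo-4,5-bis(methoxymethoxy)phenyl]-2,6-dihydroxy-2,5-dimethoxy-4-oxooct-5-enoate (racemic; not isolated) | COC(=O)C(O[Li])(OC)CC(=O)C(OC)=C(O[Li])CCc1cc(OCOC)c(OCOC)c(Br)c1Br | intermediate
16 | methyl 8-[2,3-dibromo-4,5-bis(methoxymethoxy)phenyl]-5-methoxy-2,4,6-trioxooctanoate (racemic, labile at C5; enol mixture) | COC(=O)C(=O)CC(=O)C(OC)C(=O)CCc1cc(OCOC)c(OCOC)c(Br)c1Br | intermediate
17 | methyl 2-[2,3-dibromo-4,5-bis(methoxymethoxy)benzyl]-1-hydroxy-4-methoxy-3,5-dioxocyclohexane-1-carboxylate (diastereomer mixture; not isolated) | COC(=O)C1(O)CC(=O)C(OC)C(=O)C1Cc1cc(OCOC)c(OCOC)c(Br)c1Br | intermediate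
18 | methyl 2-[2,3-dibromo-4,5-bis(methoxymethoxy)benzyl]-3,5-dihydroxy-4-methoxybenzoate | COC(=O)c1cc(O)c(OC)c(O)c1Cc1cc(OCOC)c(OCOC)c(Br)c1Br | intermediate
19 | methyl 2-(2,3-dibromo-4,5-dihydroxybenzyl)-3,5-dihydroxy-4-methoxybenzoate | COC(=O)c1cc(O)c(OC)c(O)c1Cc1cc(O)c(O)c(Br)c1Br | intermediate
20 | 3,4-dibromo-5-{[2,4-dihydroxy-6-(hydroxymethyl)-3-methoxyphenyl]methyl}benzene-1,2-diol (achiral) | COc1c(O)cc(CO)c(Cc2cc(O)c(O)c(Br)c2Br)c1O | target

## Step count and least certain steps

Total: 12 steps. Longest linear sequence: 10 steps (steps 1–5, then 8–12).

**Step 10 (key step).** The chain may rest as a stabilised enolate in which the keto-ester carbonyl is itself enolised, so that enolisation at C7 and C–C closure are slow. Retro-Claisen loss of the oxalyl terminus by methoxide, or the five-membered Dieckmann closure, could then drain material.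
Fallback: form the bridge by cross-coupling onto an intact ring A, setting out from 7 and coming back at 19. Commercial methyl 3,5-dihydroxy-4-methoxybenzoate F1 would be mono-iodinated with N-iodosuccinimide to methyl 3,5-dihydroxy-2-iodo-4-methoxybenzoate F2. This would be protected with MOMCl and iPr2NEt as methyl 2-iodo-4-methoxy-3,5-bis(methoxymethoxy)benzoate F3. Zn dust with LiCl would insert selectively into the benzylic C–Br bond of 7 to give [2,3-dibromo-4,5-bis(methoxymethoxy)benzyl]zinc bromide F4. A Negishi coupling (Pd(OAc)2, SPhos, THF, rt) of F4 with F3 should then give methyl 2-[2,3-dibromo-4,5-bis(methoxymethoxy)benzyl]-4-methoxy-3,5-bis(methoxymethoxy)benzoate F5, since zerovalent palladium inserts into the aryl iodide far faster than into the hindered, electron-rich aryl bromides. HCl in MeOH would remove all four acetals and deliver 19.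

**Step 9.** Second deprotonation of 12 may occur partly at the CH2 and not at the methyl group, and early collapse of 15 would allow proton transfer to unreacted 14 or a second addition.
Fallback: reverse the order of the two C–C bonds, setting out from 10 (as 11), 13 and 7 and coming back at 16. The symmetrical dianion 11, used in excess because it is cheap, would be acylated with 13 to give methyl 5-methoxy-2,4,6-trioxoheptanoate F6; symmetry removes the regiochemical question. F6 would be deprotonated three times with LiN(iPr)2 to the trilithium trienolate of methyl 5-methoxy-2,4,6-trioxoheptanoate F7. Alkylation of F7 with 7 at its terminal, least stabilised carbanion would give 16.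

**Step 8.** The dianion of the methoxy diketone may form incompletely, or proton exchange between 11 and the product enolate may lead to double alkylation.
Fallback: alkylate first and introduce the methoxy group afterwards, setting out from 8 and 7 and coming back at 12. Acetylacetone 8 would be converted with LiN(iPr)2 into dilithium penta-1,3-diene-2,4-diolate F8. Alkylation with 7 would give 6-[2,3-dibromo-4,5-bis(methoxymethoxy)phenyl]hexane-2,4-dione F9. Diazo transfer as in step 6 would give 3-diazo-6-[2,3-dibromo-4,5-bis(methoxymethoxy)phenyl]hexane-2,4-dione F10. Rh2(OAc)4 in neat methanol would then give 12; the large excess of alcohol favours O–H insertion over attack of the carbenoid on ring B. This costs two more steps on the ring B fragment, which is why it is not the main route.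

**Step 12.** Reduction may stall because the polyphenoxide aluminium species aggregate and precipitate, and the free catechol may oxidise during the aqueous work-up.
Fallback: reduce before deprotecting, setting out from 18 and coming back at 20. iBu2AlH in THF would reduce 18, which has only two free phenols, to {2-[2,3-dibromo-4,5-bis(methoxymethoxy)benzyl]-3,5-dihydroxy-4-methoxyphenyl}methanol F11. The acetals would then be removed with dilute aqueous HCl in THF at high dilution. Water is then the only nucleophile, so any ionisation of the benzylic alcohol returns the same alcohol, and the released formaldehyde stays as its hydrate.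

## Further compounds

F1 | step 10 | methyl 3,5-dihydroxy-4-methoxybenzoate | COC(=O)c1cc(O)c(OC)c(O)c1
F2 | step 10 | methyl 3,5-dihydroxy-2-iodo-4-methoxybenzoate | COC(=O)c1cc(O)c(OC)c(O)c1I
F3 | step 10 | methyl 2-iodo-4-methoxy-3,5-bis(methoxymethoxy)benzoate | COC(=O)c1cc(OCOC)c(OC)c(OCOC)c1I
F4 | step 10 | [2,3-dibromo-4,5-bis(methoxymethoxy)benzyl]zinc bromide | COCOc1cc(C[Zn]Br)c(Br)c(Br)c1OCOC
F5 | step 10 | methyl 2-[2,3-dibromo-4,5-bis(methoxymethoxy)benzyl]-4-methoxy-3,5-bis(methoxymethoxy)benzoate | COC(=O)c1cc(OCOC)c(OC)c(OCOC)c1Cc1cc(OCOC)c(OCOC)c(Br)c1Br
F6 | step 9 | methyl 5-methoxy-2,4,6-trioxoheptanoate (racemic, enolisable) | COC(=O)C(=O)CC(=O)C(OC)C(C)=O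
F7 | step 9 | trilithium trienolate of methyl 5-methoxy-2,4,6-trioxoheptanoate | COC(=O)C(O[Li])=CC(O[Li])=C(OC)C(O[Li])=C
F8 | step 8 | dilithium penta-1,3-diene-2,4-diolate | C=C(O[Li])C=C(C)O[Li]
F9 | step 8 | 6-[2,3-dibromo-4,5-bis(methoxymethoxy)phenyl]hexane-2,4-dione | CC(=O)CC(=O)CCc1cc(OCOC)c(OCOC)c(Br)c1Br
F10 | step 8 | 3-diazo-6-[2,3-dibromo-4,5-bis(methoxymethoxy)phenyl]hexane-2,4-dione | CC(=O)C(=[N+]=[N-])C(=O)CCc1cc(OCOC)c(OCOC)c(Br)c1Br
F11 | step 12 | {2-[2,3-dibromo-4,5-bis(methoxymethoxy)benzyl]-3,5-dihydroxy-4-methoxyphenyl}methanol | COc1c(O)cc(CO)c(Cc2cc(OCOC)c(OCOC)c(Br)c2Br)c1O
A1 | alternative 1 | methyl 3,5-diacetoxy-2-(3,4-dihydroxybenzyl)-4-methoxybenzoate | COC(=O)c1cc(OC(C)=O)c(OC)c(OC(C)=O)c1Cc1ccc(O)c(O)c1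
A2 | alternative 1 | methyl 3,5-diacetoxy-2-(2,3-dibromo-4,5-dihydroxybenzyl)-4-methoxybenzoate | COC(=O)c1cc(OC(C)=O)c(OC)c(OC(C)=O)c1Cc1cc(O)c(O)c(Br)c1Br
A3 | alternative 2 | 1,2-dimethoxy-1,3-bis(trimethylsilyloxy)buta-1,3-diene (mixture of double-bond isomers) | C=C(O[Si](C)(C)C)C(OC)=C(OC)O[Si](C)(C)C
A4 | alternative 2 | 4-(tert-butyldimethylsilyloxy)-1-[2,3-dibromo-4,5-bis(methoxymethoxy)phenyl]but-2-yn-1-one | O=C(C#CCO[Si](C)(C)C(C)(C)C)c1cc(OCOC)c(OCOC)c(Br)c1Br
A5 | alternative 2 | [2,3-dibromo-4,5-bis(methoxymethoxy)phenyl][6-(tert-butyldimethylsilyloxymethyl)-2,4-dihydroxy-3-methoxyphenyl]methanone | COc1c(O)cc(CO[Si](C)(C)C(C)(C)C)c(C(=O)c2cc(OCOC)c(OCOC)c(Br)c2Br)c1O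
A6 | alternative 3 | methyl 3-hydroxy-4-methoxy-5-(pivaloyloxy)benzoate | COC(=O)c1cc(O)c(OC)c(OC(=O)C(C)(C)C)c1
A7 | alternative 3 | formaldehyde | C=O
A8 | alternative 3 | [2,3-dibromo-4,5-bis(methoxymethoxy)phenyl]boronic acid | COCOc1cc(B(O)O)c(Br)c(Br)c1OCOC
A9 | alternative 3 | methyl 2-[2,3-dibromo-4,5-bis(methoxymethoxy)phenyl]-8-methoxy-7-(pivaloyloxy)-4H-1,3,2-benzodioxaborine-5-carboxylate | COC(=O)c1cc(OC(=O)C(C)(C)C)c(OC)c2OB(c3cc(OCOC)c(OCOC)c(Br)c3Br)OCc12
A10 | alternative 3 | methyl 2-[2,3-dibromo-4,5-bis(methoxymethoxy)benzyl]-3-hydroxy-4-methoxy-5-(pivaloyloxy)benzoate | COC(=O)c1cc(OC(=O)C(C)(C)C)c(OC)c(O)c1Cc1cc(OCOC)c(OCOC)c(Br)c1Br
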